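## Structural features

Corymbosin (17) is a flavone. Benzene ring A and 4-pyranone ring C are fused through the C4a–C8a bond, and ring B, a 3,4,5-trimethoxyphenyl group, sits on C2 of ring C through one sp2–sp2 bond. Apart from the four O-methyl carbons every carbon is sp2. There is no stereocentre (so none stand next to each other), no stereogenic axis and no configurable double bond. The compound is therefore achiral, the question of one enantiomer does not arise, and no step has to control configuration.

Ring A carries three oxygen atoms in a 1,3,5 arrangement (O1 on C8a, OH on C5, OMe on C7) with hydrogen on C6 and C8, and the C5 hydroxyl is hydrogen-bonded to the C4 carbonyl. The fragile parts are the pyranone ring, which hydroxide or amines open at C2 and short-wave UV light isomerises, and the aryl methyl ethers, of which the flanked 4'-OMe is the first to fall to Lewis acids.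

The carbon skeleton is easy to build. The real difficulty is telling the ring A oxygens apart, so that O5 ends free and O7 methylated without a selective alkylation or dealkylation. The key step uses the fact that C5(OH)–C6(H)–C7(OMe)–C8(H) is a four-carbon resorcinol monoether segment bridging C4a=C8a, which is simply the C3=C2 double bond of a monocyclic 4-pyranone. A ketene carbon becomes C5, an ynol ether supplies C6 and C7, and a diazo carbon becomes C8.

## Logic of the disconnections

**17 ⇒ 9 + 12.**
- **Bonds cut:** ring A is removed completely by cutting C4a–C5, C5–C6, C7–C8 and C8–C8a. Read backwards through 16, 15, 14 and 13, C6 and C7 leave as the two alkyne carbons of 12. C5 and C8 are rejoined to each other and C5 returns to C8a, which restores the acyl–diazo unit of 9.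
- **Reason:** the substitution pattern then follows from the mechanism. The oxygen on C5 is the former ketene oxygen and ends as the free phenol, the C7 methoxy group arrives ready-made with 12, and C6 and C8 carry hydrogen because both partners are terminal.
- **Gain:** a bicycle with an oxygen-differentiation problem becomes a monocyclic pyranone and a two-carbon alkyne, with no protecting group and no late O-methylation or demethylation.
- **Demands on the forward step:**
  - Nitrogen must leave 9 without excitation of the arylpyranone chromophore. The strong UV band of the diazoketone overlaps that chromophore, so the weak long-wave diazo band has to be addressed with violet/blue light.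
  - 13 must be captured by 12 faster than it dimerises, which calls for excess 12, kept cold and enclosed because it is volatile.
  - The excess of 12 should be stripped before heating, so that the new phenol never meets hot ynol ether.
  - The pyranone C2=C3 bond must serve as the terminus of the 6π closure. This is the untested element.

**9 ⇒ 7 (through 8).** The bond between the acyl carbon and the diazo carbon is cut. Acylation of a one-carbon diazoalkane is the most direct entry to a terminal diazoketone and leads back to a stable, crystalline acid. Activation must not engage the pyranone carbonyl. The diazoalkane must not add across the doubly activated C2=C3 bond, so its amount is held near one equivalent and a tertiary amine takes up the acid released. This is permissible because 8 has no α-hydrogen.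

**7 ⇒ 5 (through 6).** One ring C–O bond of the pyranone is cut and the ethyl ester is restored. A 1,3,5-tricarbonyl chain has only one six-membered cyclodehydration mode, so ring C reduces to an open chain at no cost in selectivity. Both the ring closure and the ester cleavage must run in acid, since aqueous base would reopen the pyranone.

**5 ⇒ 3 + 4.** The C2–C3 bond of the hexanoate chain is cut, which releases a non-enolisable two-carbon diester and a simple β-diketone. The forward condensation must acylate the terminal methyl group of 3 and not its central carbon. Equilibrating alkoxide conditions are relied on, under which only the terminal product is withdrawn as a doubly enolised salt.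

**3 ⇒ 1 + 2.** The C2–C3 bond of the butanedione is cut, giving a purchasable aryl methyl ketone and a bulk ester. The only requirement is enough base to hold 3 as its enolate and so drive the equilibrium.

**12 ⇒ 10 (through 11).** No C–C bond is cut. The two π bonds of the alkyne are traced back to one C–O and one C–Cl σ bond of a purchasable haloacetal. The forward twofold elimination needs a third equivalent of strong base, so that the volatile product rests as the involatile salt 11 until the solvent has gone.

## Other disconnections considered

**Alternative 1:**
- **Cut:** C4a–C5, made at the chalcone stage, so that ring A unravels to methyl (E)-3,5,7-trioxo-9-(3,4,5-trimethoxyphenyl)non-8-enoate A1.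
- **Forward key step:** base would enolise C6 of A1, this carbon would attack the ester carbon C1 (intramolecular Claisen condensation), and enolisation would give (E)-2',4',6'-trihydroxy-3,4,5-trimethoxychalcone A2.
- **In favour:** the folding copies the biosynthetic one. One C–C bond closes ring A with cheap ionic chemistry, and the two equivalent ortho-hydroxyls of A2 leave no regiochemical question for the later closure of ring C.
- **Against:**
  - A1 has several competing modes: aldol closure of C2 onto C7, lactonisation of the C5 enol onto C1 to a 4-hydroxy-2-pyranone, and conjugate addition to the cinnamoyl enone. Only the reaction conditions choose between them.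
  - A1 itself requires polyanion acylation chemistry.
  - A2 still needs oxidative closure to the flavone level and then a selective 7-O-methylation.
- **Structure:** both plans build ring A from acyclic carbon, but here ring C and its oxidation level remain to be made and the ring A oxygens emerge undifferentiated.
- **Mechanism:** the Claisen folding of triketo esters is an established reaction type that needs no light and no diazo compound. On precedent and on handling it is better than the chosen key step. In the chosen plan, however, regiochemistry is set by reagent polarity and not by conditions.
- **Step economy:** two or three steps to A1 and about three after A2 make it equal at best.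

**Alternative 2:**
- **Cut:** O1–C8a, C4–C4a and O1–C2, so ring C is removed and ring A is bought as an arene.
- **Forward key step:**
  - Fluoride would release 3,5-dimethoxybenzyne A4 from 3,5-dimethoxy-2-(trimethylsilyl)phenyl triflate A3.
  - The carboxylate of 3-(3,4,5-trimethoxyphenyl)propiolic acid A5 would add through oxygen to the aryne carbon remote from the neighbouring methoxy group.
  - The aryl anion next to that methoxy group would attack the acyl carbon.
  - The resulting o-hydroxyaryl ynone would close in a 6-endo sense to 5,7,3',4',5'-pentamethoxyflavone A6.
- **In favour:** the route is convergent and forms three bonds in one mild operation. The dependable regiochemistry of nucleophilic addition to 3-alkoxyarynes matches the 5,7 pattern.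
- **Against:**
  - Proton transfer to the aryl anion can stop the cascade at the simple aryl ester.
  - 5-exo closure competes with the 6-endo mode.
  - A3 and A5 each need several steps.
  - A6 carries five methyl ethers, of which only the 5-OMe may be removed. Chelation-directed Lewis acid cleavage is well founded, but the flanked 4'-OMe is also labile.
- **Structure:** it constructs ring C, which is the easy ring, and postpones the oxygen differentiation to a final deprotection. The chosen plan delivers 5-OH and 7-OMe directly.
- **Mechanism:** the ionic cascade rests on closer precedent and avoids diazo compounds, photochemistry and a volatile ynol ether, and on these points it is the better plan.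
- **Step economy:** convergence is equal, and the overall count with the preparations of A3 and A5 plus the demethylation is comparable or slightly higher.

**Alternative 3:**
- **Cut:** C4–C4a and O1–C2.
- **Forward key step:** phloroglucinol A7 and ethyl 3-oxo-3-(3,4,5-trimethoxyphenyl)propanoate A8 would be heated together without solvent. C-acylation of the arene and cyclodehydration, with loss of ethanol and water, would give 5,7-dihydroxy-3',4',5'-trimethoxyflavone A9.
- **In favour:** both partners can be bought. The threefold symmetry of A7 removes every regiochemical question, and ring C closes in one reagent-free operation.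
- **Against:**
  - The temperature is very high.
  - The coumarin-forming (Pechmann-type) mode competes.
  - A9 still needs a 7-O-methylation, whose selectivity rests on the chelation of the 5-hydroxyl.
- **Structure:** it leaves the actual problem, O5 versus O7, to a final selective alkylation, although that selectivity is among the most reliable in flavonoid chemistry.
- **Mechanism:** it is fully precedented and therefore safer than the chosen key step.
- **Step economy:** two steps from commercial material make it clearly better than the chosen plan, as does the absence of hazardous reagents. The chosen plan offers only that the ring A pattern is set by mechanism without any selectivity step, and that it opens a new way of annulating a pyranone.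

Key step: step 6

Remark on the chemistry: 17 has no stereogenic element and is made as the achiral compound it is. 14 and 16 each hold one transient sp3 stereocentre, form as racemates and lose it on the way to 17.

## Route

Step 1
Reactants: 1 3',4',5'-trimethoxyacetophenone; 2 ethyl acetate
Product: 3 1-(3,4,5-trimethoxyphenyl)butane-1,3-dione
Conditions: NaH (2.2 equiv), 2 (3 equiv), THF, 0 °C → reflux; cold aq. HCl
Reagents that add atoms: none
Why: Crossed Claisen condensation in which the enolate of 1 attacks 2 and irreversible deprotonation of the β-diketone drives the equilibrium. Self-condensation of 2 only gives a by-product that is removed on work-up, and the aryl ethers are inert to the base.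

Step 2
Reactants: 3 1-(3,4,5-trimethoxyphenyl)butane-1,3-dione; 4 diethyl oxalate
Product: 5 ethyl 2,4,6-trioxo-6-(3,4,5-trimethoxyphenyl)hexanoate (enolised)
Conditions: NaOEt (2.5 equiv), 4 (1.3 equiv), EtOH–THF, 0 °C → rt → 50 °C; cold aq. HCl, filter
Reagents that add atoms: none
Why: Crossed Claisen condensation (oxalylation) with a non-enolisable, very electrophilic diester, the reaction type behind the classical chelidonic acid synthesis and the usual way from aroylacetones to 6-arylcomanic acids. Acylation at the central carbon is reversible under ethoxide, whereas acylation at the methyl group gives a product that leaves the equilibrium as its doubly enolised disodium salt.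

Step 3
Reactants: 5 ethyl 2,4,6-trioxo-6-(3,4,5-trimethoxyphenyl)hexanoate
Product: 7 4-oxo-6-(3,4,5-trimethoxyphenyl)-4H-pyran-2-carboxylic acid, via pyranone ethyl ester 6 (not isolated)
Conditions: conc. HCl–AcOH (1:2), 100 °C; dilute with water, filter
Reagents that add atoms: water, SMILES O
Why: Acid-catalysed cyclodehydration of a 1,3,5-tricarbonyl chain to the 4-pyranone, for which only one six-membered mode exists, followed in the same pot by acid ester hydrolysis. Acid is chosen because hydroxide would open the pyranone, and aqueous HCl at this temperature does not cleave aryl methyl ethers or decarboxylate the acid.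

Step 4
Reactants: 7 4-oxo-6-(3,4,5-trimethoxyphenyl)-4H-pyran-2-carboxylic acid
Product: 9 2-(2-diazoacetyl)-6-(3,4,5-trimethoxyphenyl)-4H-pyran-4-one, via acid chloride 8 (not isolated)
Conditions: (COCl)2 (1.3 equiv), cat. DMF, CH2Cl2, 0 °C → rt, evaporate; CH2N2 (1.3 equiv, Et2O), Et3N (1.1 equiv), THF, −10 → 0 °C, dark; AcOH quench
Reagents that add atoms: oxalyl chloride, SMILES O=C(Cl)C(=O)Cl (chlorine of 8 only); diazomethane, SMILES C=[N+]=[N-]
Why: DMF-catalysed acid chloride formation, then acylation of diazomethane (first stage of the Arndt–Eistert sequence) in the Newman–Beal variant, where triethylamine takes up HCl so that little more than one equivalent of diazomethane is needed and no chloromethyl ketone forms. 8 has no α-hydrogen, so the amine cannot turn it into a ketene, and the small excess at low temperature spares the electron-poor C2=C3 bond from dipolar cycloaddition.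

Step 5
Reactants: 10 chloroacetaldehyde dimethyl acetal
Product: 12 methoxyacetylene, via sodium methoxyacetylide 11 (not isolated)
Conditions: NaNH2 (3.1 equiv), liq. NH3, −33 °C; evaporate NH3; cold sat. aq. NaCl, then warm and distil into a −78 °C trap; keep as a dried ClCH2CH2Cl solution at −20 °C
Reagents that add atoms: sodium amide, SMILES [Na+].[NH2-] (sodium of 11 only)
Why: Two successive β-eliminations remove methanol and HCl, and a third equivalent of amide holds the product as the involatile acetylide 11 until the ammonia has gone; this is the standard preparation of the lower alkoxyacetylenes from haloacetals. Cold brine liberates 12, which distils straight out of the basic mixture. Because its alkyl group has no β-hydrogen, 12 cannot fragment by the retro-ene path open to its higher homologues.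

Step 6
Reactants: 9 2-(2-diazoacetyl)-6-(3,4,5-trimethoxyphenyl)-4H-pyran-4-one; 12 methoxyacetylene
Product: 17 corymbosin [5-hydroxy-7-methoxy-2-(3,4,5-trimethoxyphenyl)-4H-chromen-4-one], via pyranylketene 13 (not isolated), via cyclobutenone 14 (not isolated), via dienylketene 15 (not isolated), via cyclohexadienone 16 (not isolated)
Conditions: 12 (4 equiv), dry degassed ClCH2CH2Cl, LED 420–450 nm, 5 °C, closed Pyrex vessel or FEP flow coil; evaporate excess 12 and solvent; PhMe, 110 °C, Ar
Reagents that add atoms: none
Why: Proposed new method: the closest known reaction type is the Danheiser benzannulation in its photo-Wolff form, established for vinyl, aryl and heteroaryl diazomethyl ketones with alkoxy- and silyloxyalkynes but not with the C2=C3 bond of a 4-pyranone as the ene part. Excitation of the weak long-wave diazo band expels N2 from the s-Z conformer of 9 while the pyranyl group shifts from the carbonyl carbon to the diazo carbon (C8–C8a), giving ketene 13. The electrophilic ketene carbon (future C5) bonds to the nucleophilic CH terminus of 12 (C5–C6) and the ketene α-carbon to the methoxy-bearing carbon (C7–C8), so the [2+2] addition should give only the 3-methoxy-4-pyranyl isomer 14. At 110 °C 14 opens reversibly in a conrotatory 4π sense by cleavage of C5–C8; only isomer 15, with the pyranyl group cis to the ketenyl carbon, can react on, and the unproductive isomer returns through 14. Ring A, the only ring formed, closes by a disrotatory 6π electrocyclisation joining the ketene carbon to pyranone C3 (C4a–C5), a polarity-matched union because C3 is the β-carbon of the ring enol ether. Enolisation of 16, whose C4a–H lies between two carbonyl groups, gives the chelated C5 phenol irreversibly. No stereocentre is created in 17, since the sp3 carbons of 14 and 16 are transient and racemic. The step needs chemoselective excitation (secured by irradiating beyond the absorption edge of the arylpyranone), regioselective [2+2] addition (secured by the polarity of the ynol ether) and site-selective closure (secured because the other neighbour of pyranone C2 is the ring oxygen).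

## Compound list

1 | 3',4',5'-trimethoxyacetophenone | CC(=O)c1cc(OC)c(OC)c(OC)c1 | starting material
2 | ethyl acetate | CCOC(C)=O | starting material
3 | 1-(3,4,5-trimethoxyphenyl)butane-1,3-dione | CC(=O)CC(=O)c1cc(OC)c(OC)c(OC)c1 | intermediate
4 | diethyl oxalate | CCOC(=O)C(=O)OCC | starting material
5 | ethyl 2,4,6-trioxo-6-(3,4,5-trimethoxyphenyl)hexanoate | CCOC(=O)C(=O)CC(=O)CC(=O)c1cc(OC)c(OC)c(OC)c1 | intermediate
6 | ethyl 4-oxo-6-(3,4,5-trimethoxyphenyl)-4H-pyran-2-carboxylate | CCOC(=O)c1cc(=O)cc(-c2cc(OC)c(OC)c(OC)c2)o1 | intermediate
7 | 4-oxo-6-(3,4,5-trimethoxyphenyl)-4H-pyran-2-carboxylic acid | OC(=O)c1cc(=O)cc(-c2cc(OC)c(OC)c(OC)c2)o1 | intermediate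
8 | 4-oxo-6-(3,4,5-trimethoxyphenyl)-4H-pyran-2-carbonyl chloride | ClC(=O)c1cc(=O)cc(-c2cc(OC)c(OC)c(OC)c2)o1 | intermediate
9 | 2-(2-diazoacetyl)-6-(3,4,5-trimethoxyphenyl)-4H-pyran-4-one | COc1cc(-c2cc(=O)cc(C(=O)C=[N+]=[N-])o2)cc(OC)c1OC | intermediate
10 | chloroacetaldehyde dimethyl acetal | COC(CCl)OC | starting material
11 | sodium methoxyacetylide | [Na+].[C-]#COC | intermediate
12 | methoxyacetylene | C#COC | intermediate
13 | 2-[4-oxo-6-(3,4,5-trimethoxyphenyl)-4H-pyran-2-yl]ethen-1-one | O=C=Cc1cc(=O)cc(-c2cc(OC)c(OC)c(OC)c2)o1 | intermediate
14 | 3-methoxy-4-[4-oxo-6-(3,4,5-trimethoxyphenyl)-4H-pyran-2-yl]cyclobut-2-en-1-one (racemic) | COC1=CC(=O)C1c1cc(=O)cc(-c2cc(OC)c(OC)c(OC)c2)o1 | intermediate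
15 | (3E)-3-methoxy-4-[4-oxo-6-(3,4,5-trimethoxyphenyl)-4H-pyran-2-yl]buta-1,3-dien-1-one (pyranyl cis to the ketenyl carbon) | O=C=C/C(OC)=C\c1cc(=O)cc(-c2cc(OC)c(OC)c(OC)c2)o1 | intermediate
16 | 7-methoxy-2-(3,4,5-trimethoxyphenyl)-4aH-chromene-4,5-dione (racemic) | COC1=CC(=O)C2C(=O)C=C(c3cc(OC)c(OC)c(OC)c3)OC2=C1 | intermediate
17 | corymbosin, 5-hydroxy-7-methoxy-2-(3,4,5-trimethoxyphenyl)-4H-chromen-4-one (achiral) | COc1cc(O)c2c(=O)cc(-c3cc(OC)c(OC)c(OC)c3)oc2c1 | target

## Step count and least certain steps

Total: 6 steps. The longest linear sequence is 5 steps (steps 1, 2, 3, 4, 6). Step 5 is a one-step side branch.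

**Step 6 (key step, carries the label).**

The most likely failure is stalling after the [2+2] stage. The opening of 14 is reversible. If the 6π closure onto the cross-conjugated, acceptor-substituted C2=C3 bond is slow, oligomerisation of the dienylketene and its capture by adventitious nucleophiles take over.

Secondary risks:
- Photoisomerisation of the arylpyranone, if the light reaches its absorption band.
- Dimerisation of the first ketene, if the volatile alkyne escapes from the irradiated solution.
- O-acylation of the product phenol by ketene, which mild methanolysis during work-up would reverse.

The fallback uses only known chemistry and builds ring C onto a purchased ring A. It sets out from 1 and comes back at 17.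
- 1 is C-acylated with diethyl carbonate and sodium hydride to ethyl 3-oxo-3-(3,4,5-trimethoxyphenyl)propanoate F1.
- This is fused with phloroglucinol without solvent at about 240 °C to 5,7-dihydroxy-2-(3,4,5-trimethoxyphenyl)-4H-chromen-4-one F2.
- This is methylated with one equivalent of dimethyl sulfate and potassium carbonate in acetone. The chelated 5-hydroxyl stays behind and the 7-hydroxyl reacts, giving 17.

The price is that compounds 3 to 16 are abandoned.

**Step 4.**

The most likely failure is 1,3-dipolar cycloaddition of diazomethane across the C2=C3 bond, which two carbonyl groups activate in 8 and 9. Next come activation of the pyranone carbonyl oxygen by the chlorinating agent and hydrolysis of the sensitive acid chloride during handling.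

The fallback replaces diazoalkane acylation by diazo transfer and needs no diazomethane. It sets out from 3 and comes back at 9.
- The dianion of 3 (LDA, THF) is acylated at its terminal carbon with methyl 2,2-dimethoxypropanoate to 6,6-dimethoxy-1-(3,4,5-trimethoxyphenyl)heptane-1,3,5-trione F3.
- Aqueous acid closes the pyranone and unmasks the ketone to give 2-acetyl-6-(3,4,5-trimethoxyphenyl)-4H-pyran-4-one F4.
- Its lithium enolate (LiHMDS, −78 °C) is acylated with 2,2,2-trifluoroethyl trifluoroacetate to 4,4,4-trifluoro-1-[4-oxo-6-(3,4,5-trimethoxyphenyl)-4H-pyran-2-yl]butane-1,3-dione F5.
- This is treated crude with methanesulfonyl azide, triethylamine and water in acetonitrile (detrifluoroacetylative diazo transfer) to give 9.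

**Step 2.**

The most likely failure is retro-Claisen cleavage of 3 by ethoxide, with oxalylation of the liberated methyl ketone, which shortens the chain. Lasting acylation at the central carbon or lactonisation of an enolate onto the ester are further possibilities.

The fallback blocks the central carbon before the oxalylation. It sets out from 3 and comes back at 7.
- 3 is condensed with N,N-dimethylformamide dimethyl acetal to 2-[(dimethylamino)methylidene]-1-(3,4,5-trimethoxyphenyl)butane-1,3-dione F6, in which only the acetyl methyl group can still enolise.
- Claisen condensation with 4 (NaH, THF) and acidification close the ring with loss of the amine, giving ethyl 4-oxo-5-(3,4,5-trimethoxybenzoyl)-4H-pyran-2-carboxylate F7.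
- Hot aqueous acid adds water at the unsubstituted C6 and opens the ring. The formyl group is lost by retro-Claisen cleavage, the ester is hydrolysed, and the 2,4,6-trioxo chain recloses on the aroyl carbonyl to give 7.

**Step 5.**

The most likely failures are evaporative loss and acid- or heat-triggered polymerisation of the very volatile ynol ether during liberation and distillation, and incomplete second elimination.

The fallback uses a storable, higher-boiling C-silylated ynol ether and removes the silyl group after the annulation. It sets out from 10 (with 9 as partner) and comes back at 17.
- 10 is treated with lithium diethylamide (3 equiv) in THF to give lithium methoxyacetylide F8 in solution.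
- This is quenched with chlorotrimethylsilane to (methoxyethynyl)trimethylsilane F9.
- This is used with 9 under the conditions of step 6. The silyl-bearing carbon is still the nucleophilic terminus, so 5-hydroxy-7-methoxy-6-(trimethylsilyl)-2-(3,4,5-trimethoxyphenyl)-4H-chromen-4-one F10 should result.
- Ipso-protonation with trifluoroacetic acid in CH2Cl2 removes the silyl group from this electron-rich position and gives 17.

## Further compounds

F1 | step 6 | ethyl 3-oxo-3-(3,4,5-trimethoxyphenyl)propanoate | CCOC(=O)CC(=O)c1cc(OC)c(OC)c(OC)c1
F2 | step 6 | 5,7-dihydroxy-2-(3,4,5-trimethoxyphenyl)-4H-chromen-4-one | COc1cc(-c2cc(=O)c3c(O)cc(O)cc3o2)cc(OC)c1OC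
F3 | step 4 | 6,6-dimethoxy-1-(3,4,5-trimethoxyphenyl)heptane-1,3,5-trione | CC(OC)(OC)C(=O)CC(=O)CC(=O)c1cc(OC)c(OC)c(OC)c1
F4 | step 4 | 2-acetyl-6-(3,4,5-trimethoxyphenyl)-4H-pyran-4-one | CC(=O)c1cc(=O)cc(-c2cc(OC)c(OC)c(OC)c2)o1
F5 | step 4 | 4,4,4-trifluoro-1-[4-oxo-6-(3,4,5-trimethoxyphenyl)-4H-pyran-2-yl]butane-1,3-dione | O=C(CC(=O)C(F)(F)F)c1cc(=O)cc(-c2cc(OC)c(OC)c(OC)c2)o1
F6 | step 2 | 2-[(dimethylamino)methylidene]-1-(3,4,5-trimethoxyphenyl)butane-1,3-dione | CC(=O)C(=CN(C)C)C(=O)c1cc(OC)c(OC)c(OC)c1
F7 | step 2 | ethyl 4-oxo-5-(3,4,5-trimethoxybenzoyl)-4H-pyran-2-carboxylate | CCOC(=O)c1cc(=O)c(C(=O)c2cc(OC)c(OC)c(OC)c2)co1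
F8 | step 5 | lithium methoxyacetylide | [Li+].[C-]#COC
F9 | step 5 | (methoxyethynyl)trimethylsilane | COC#C[Si](C)(C)C
F10 | step 5 | 5-hydroxy-7-methoxy-6-(trimethylsilyl)-2-(3,4,5-trimethoxyphenyl)-4H-chromen-4-one | COc1cc2oc(-c3cc(OC)c(OC)c(OC)c3)cc(=O)c2c(O)c1[Si](C)(C)C
A1 | alternative 1 | methyl (E)-3,5,7-trioxo-9-(3,4,5-trimethoxyphenyl)non-8-enoate | COC(=O)CC(=O)CC(=O)CC(=O)/C=C/c1cc(OC)c(OC)c(OC)c1
A2 | alternative 1 | (E)-2',4',6'-trihydroxy-3,4,5-trimethoxychalcone | COc1cc(/C=C/C(=O)c2c(O)cc(O)cc2O)cc(OC)c1OC
A3 | alternative 2 | 3,5-dimethoxy-2-(trimethylsilyl)phenyl trifluoromethanesulfonate | COc1cc(OC)c([Si](C)(C)C)c(OS(=O)(=O)C(F)(F)F)c1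
A4 | alternative 2 | 3,5-dimethoxybenzyne | C1#CC(OC)=CC(OC)=C1
A5 | alternative 2 | 3-(3,4,5-trimethoxyphenyl)propiolic acid | OC(=O)C#Cc1cc(OC)c(OC)c(OC)c1
A6 | alternative 2 | 5,7,3',4',5'-pentamethoxyflavone | COc1cc(OC)c2c(=O)cc(-c3cc(OC)c(OC)c(OC)c3)oc2c1
A7 | alternative 3 | phloroglucinol | Oc1cc(O)cc(O)c1
A8 | alternative 3 | ethyl 3-oxo-3-(3,4,5-trimethoxyphenyl)propanoate | CCOC(=O)CC(=O)c1cc(OC)c(OC)c(OC)c1
A9 | alternative 3 | 5,7-dihydroxy-3',4',5'-trimethoxyflavone | COc1cc(-c2cc(=O)c3c(O)cc(O)cc3o2)cc(OC)c1OC
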